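**Retrosynthetic overview**
1. The target is (3S,5S,6S,3'R,6'R)-5,6-dihydro-β,ε-carotene-3,5,6,3'-tetrol; it is released in the last step by global desilylation of the fully silylated C40 polyene.
2. Key disconnection C14'–C15' (sp2–sp2): one-pot Zr-catalysed methylalumination of a C18 terminal tetraenyne (ε half, alkyne C13'≡C14'–H) followed by Pd/Zn-co-catalysed alkenyl–alkenyl coupling with a C21 (E)-pentaenyl iodide (trihydroxy-ring half). Enabling feature: C14' is the CH end of the E-trisubstituted C13'=C14' olefin whose C13' carries the C20' methyl (retron of syn-methylmetalation of a terminal alkyne), C15' is the CH end of the E-disubstituted C15=C15' olefin (retron of an aldehyde-derived vinyl iodide), and all five stereocentres sit far away in the two rings.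
3. C21 iodide: Takai iodo-olefination of a C20 aldehyde, reached by two HWE/DIBAL C5 homologations of a C10 α-hydroxy aldehyde; C5/C6 come from Sharpless epoxidation plus Ti-mediated opening at C5 with inversion, C3 from actinol.
4. C18 alkyne: (R)-α-ionone, HWE to the C15 nitrile, allylic oxidation at C3', trans-selective ketone reduction, DIBAL, HWE with a silylpropargyl phosphonate, C-desilylation.
5. Rings: no carbocycle is built. The ε ring (cyclohexene C1'–C6') comes intact from (R)-α-ionone and the trihydroxycyclohexane ring (C1–C6) from actinol; the only ring formed is the transient C5–C6 oxirane (step 5), opened again in step 6.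

Key step: step 21

Remark: (4R,6R)-actinol and (R)-α-ionone are taken as purchasable single enantiomers; minor geometric isomers that the olefinations may give are removed by chromatography at the stage where they arise, and all polyenes are handled under argon in dim light.

**Fragment with the trihydroxy ring (C21 iodide)**

Step 1
Reactants: 1 (4R,6R)-4-hydroxy-2,2,6-trimethylcyclohexan-1-one (actinol)
Product: 2 (4R,6R)-4-[(tert-butyldimethylsilyl)oxy]-2,2,6-trimethylcyclohexan-1-one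
Conditions: TBSCl, imidazole, DMF, rt
Reagents that add atoms: tert-butyldimethylsilyl chloride, CC(C)(C)[Si](C)(C)Cl
Why: Standard silylation of the only hydroxyl group; no stereocentre is touched.

Step 2
Reactants: 2 (4R,6R)-4-[(tert-butyldimethylsilyl)oxy]-2,2,6-trimethylcyclohexan-1-one
Product: 3 (4R)-4-[(tert-butyldimethylsilyl)oxy]-2,6,6-trimethylcyclohex-1-en-1-yl trifluoromethanesulfonate
Conditions: LiN(iPr)2, THF, −78 °C; then PhNTf2, −78 °C to rt
Reagents that add atoms: N-phenylbis(trifluoromethanesulfonimide), O=S(=O)(N(c1ccccc1)S(=O)(=O)C(F)(F)F)C(F)(F)F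
Why: Enol triflate formation; deprotonation can occur only at the methyl-bearing α-carbon because the other α-carbon is quaternary, and O-sulfonylation of the enolate gives the tetrasubstituted enol triflate, removing the methyl stereocentre as planned.

Step 3
Reactants: 3 (4R)-4-[(tert-butyldimethylsilyl)oxy]-2,6,6-trimethylcyclohex-1-en-1-yl trifluoromethanesulfonate
Product: 4 methyl (4R)-4-[(tert-butyldimethylsilyl)oxy]-2,6,6-trimethylcyclohex-1-ene-1-carboxylate
Conditions: CO (1 atm), MeOH, Pd(OAc)2 (5 mol %), PPh3, Et3N, DMF, 65 °C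
Reagents that add atoms: carbon monoxide, [C-]#[O+]; methanol, CO
Why: Pd-catalysed alkoxycarbonylation of a vinyl triflate (oxidative addition, CO insertion, methanolysis of the acyl-palladium species) should deliver the enoate and so bring in C7.

Step 4
Reactants: 4 methyl (4R)-4-[(tert-butyldimethylsilyl)oxy]-2,6,6-trimethylcyclohex-1-ene-1-carboxylate
Product: 5 [(4R)-4-[(tert-butyldimethylsilyl)oxy]-2,6,6-trimethylcyclohex-1-en-1-yl]methanol
Conditions: iBu2AlH (2.3 equiv), CH2Cl2, −78 °C; Rochelle salt work-up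
Reagents that add atoms: none
Why: DIBAL 1,2-reduction of the hindered conjugated ester should stop at the allylic alcohol and leave the silyl ether alone.

Step 5
Reactants: 5 [(4R)-4-[(tert-butyldimethylsilyl)oxy]-2,6,6-trimethylcyclohex-1-en-1-yl]methanol
Product: 6 [(1R,4S,6R)-4-[(tert-butyldimethylsilyl)oxy]-2,2,6-trimethyl-7-oxabicyclo[4.1.0]heptan-1-yl]methanol (oxirane oxygen trans to the silyloxy group)
Conditions: t-BuOOH, Ti(OiPr)4 (10 mol %), D-(−)-diethyl tartrate (12 mol %), 4 Å MS, CH2Cl2, −20 °C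
Reagents that add atoms: tert-butyl hydroperoxide, CC(C)(C)OO
Why: Sharpless asymmetric epoxidation; with the D-(−)-tartrate the titanium-bound peroxide should be delivered, under reagent control, to the face of the C5=C6 olefin opposite the C3 silyloxy group, which sets C5 and C6 as the anti-epoxide.

Step 6
Reactants: 6 [(1R,4S,6R)-4-[(tert-butyldimethylsilyl)oxy]-2,2,6-trimethyl-7-oxabicyclo[4.1.0]heptan-1-yl]methanol
Product: 7 (1S,2R,5S)-5-[(tert-butyldimethylsilyl)oxy]-2-hydroxy-2-(hydroxymethyl)-1,3,3-trimethylcyclohexyl benzoate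
Conditions: PhCO2H, Ti(OiPr)4 (1.5 equiv), CH2Cl2, rt
Reagents that add atoms: benzoic acid, OC(=O)c1ccccc1
Why: Ti(OiPr)4-mediated opening of a 2,3-epoxy alcohol at its distal carbon by a carboxylate with inversion; chelation of the C7 alkoxide and the oxirane oxygen activates the C5–O bond while C6 is shielded by the quaternary C1, so the benzoate should enter at C5 on the face cis to the C3 silyloxy group and the former oxirane oxygen should stay on C6 as the trans tertiary hydroxyl, the tertiary ester being slow to migrate.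

Step 7
Reactants: 7 (1S,2R,5S)-5-[(tert-butyldimethylsilyl)oxy]-2-hydroxy-2-(hydroxymethyl)-1,3,3-trimethylcyclohexyl benzoate
Product: 8 (1S,2S,5S)-5-[(tert-butyldimethylsilyl)oxy]-2-formyl-2-hydroxy-1,3,3-trimethylcyclohexyl benzoate
Conditions: TEMPO (10 mol %), PhI(OAc)2, CH2Cl2, rt
Reagents that add atoms: none
Why: Oxoammonium (TEMPO) oxidation converts only the primary alcohol; the tertiary hydroxyl and the tertiary benzoate cannot be oxidised and the new aldehyde has no α-hydrogen to epimerise.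

Step 8
Reactants: 8 (1S,2S,5S)-5-[(tert-butyldimethylsilyl)oxy]-2-formyl-2-hydroxy-1,3,3-trimethylcyclohexyl benzoate
Product: 9 (1S,2S,5S)-5-[(tert-butyldimethylsilyl)oxy]-2-[(1E,3E)-4-cyano-3-methylbuta-1,3-dien-1-yl]-2-hydroxy-1,3,3-trimethylcyclohexyl benzoate
Conditions: (EtO)2P(O)CH2C(Me)=CHCN, NaN(SiMe3)2 (anion pre-formed), THF, −78 to 0 °C
Reagents that add atoms: diethyl [(2E)-3-cyano-2-methylprop-2-en-1-yl]phosphonate, CCOP(=O)(OCC)C/C(C)=C/C#N
Why: Horner–Wadsworth–Emmons olefination with the nitrile-stabilised allylic phosphonate anion should form the E C7=C8 olefin and bring in C8–C11 with the 9E geometry of the reagent; the stabilised anion is too weak a base to deprotonate the tertiary hydroxyl.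

Step 9
Reactants: 9 (1S,2S,5S)-5-[(tert-butyldimethylsilyl)oxy]-2-[(1E,3E)-4-cyano-3-methylbuta-1,3-dien-1-yl]-2-hydroxy-1,3,3-trimethylcyclohexyl benzoate
Product: 10 (2E,4E)-5-[(1S,2S,4S)-4-[(tert-butyldimethylsilyl)oxy]-1,2-dihydroxy-2,6,6-trimethylcyclohexyl]-3-methylpenta-2,4-dienal
Conditions: iBu2AlH (4.5 equiv), CH2Cl2, −78 °C; Rochelle salt, then wet silica gel
Reagents that add atoms: water, O
Why: DIBAL adds one hydride to the nitrile so that aqueous work-up delivers the dienal, and the same reagent cleaves the benzoate reductively, freeing the 5,6-diol without basic hydrolysis.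

Step 10
Reactants: 10 (2E,4E)-5-[(1S,2S,4S)-4-[(tert-butyldimethylsilyl)oxy]-1,2-dihydroxy-2,6,6-trimethylcyclohexyl]-3-methylpenta-2,4-dienal
Product: 11 (2E,4E,6E,8E)-9-[(1S,2S,4S)-4-[(tert-butyldimethylsilyl)oxy]-1,2-dihydroxy-2,6,6-trimethylcyclohexyl]-3,7-dimethylnona-2,4,6,8-tetraenenitrile
Conditions: (EtO)2P(O)CH2C(Me)=CHCN, NaN(SiMe3)2 (anion pre-formed), THF, −78 to 0 °C
Reagents that add atoms: diethyl [(2E)-3-cyano-2-methylprop-2-en-1-yl]phosphonate, CCOP(=O)(OCC)C/C(C)=C/C#N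
Why: A second Horner–Wadsworth–Emmons olefination should form the E C11=C12 olefin and add C12–C15; the two tertiary hydroxyls are not deprotonated by the stabilised anion and need no protection here.

Step 11
Reactants: 11 (2E,4E,6E,8E)-9-[(1S,2S,4S)-4-[(tert-butyldimethylsilyl)oxy]-1,2-dihydroxy-2,6,6-trimethylcyclohexyl]-3,7-dimethylnona-2,4,6,8-tetraenenitrile
Product: 12 (2E,4E,6E,8E)-9-[(1S,2S,4S)-4-[(tert-butyldimethylsilyl)oxy]-2,6,6-trimethyl-1,2-bis[(triethylsilyl)oxy]cyclohexyl]-3,7-dimethylnona-2,4,6,8-tetraenenitrile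
Conditions: Et3SiOTf, 2,6-lutidine, CH2Cl2, 0 °C to rt
Reagents that add atoms: triethylsilyl trifluoromethanesulfonate, CC[Si](CC)(CC)OS(=O)(=O)C(F)(F)F
Why: Silyl triflate with a hindered pyridine base silylates both hindered tertiary hydroxyls; this is done at the nitrile stage because the electron-poor tetraenenitrile disfavours ionisation at C6 and no enolisable aldehyde is present.

Step 12
Reactants: 12 (2E,4E,6E,8E)-9-[(1S,2S,4S)-4-[(tert-butyldimethylsilyl)oxy]-2,6,6-trimethyl-1,2-bis[(triethylsilyl)oxy]cyclohexyl]-3,7-dimethylnona-2,4,6,8-tetraenenitrile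
Product: 13 (2E,4E,6E,8E)-9-[(1S,2S,4S)-4-[(tert-butyldimethylsilyl)oxy]-2,6,6-trimethyl-1,2-bis[(triethylsilyl)oxy]cyclohexyl]-3,7-dimethylnona-2,4,6,8-tetraenal
Conditions: iBu2AlH (1.5 equiv), toluene, −78 °C; Rochelle salt, then wet silica gel (Et3N-buffered)
Reagents that add atoms: water, O
Why: DIBAL half-reduction of the conjugated nitrile and hydrolytic work-up should give the C20 tetraenal without touching the silyl ethers.

Step 13
Reactants: 13 (2E,4E,6E,8E)-9-[(1S,2S,4S)-4-[(tert-butyldimethylsilyl)oxy]-2,6,6-trimethyl-1,2-bis[(triethylsilyl)oxy]cyclohexyl]-3,7-dimethylnona-2,4,6,8-tetraenal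
Product: 14 (1E,3E,5E,7E,9E)-1-iodo-4,8-dimethyl-10-[(1S,2S,4S)-4-[(tert-butyldimethylsilyl)oxy]-2,6,6-trimethyl-1,2-bis[(triethylsilyl)oxy]cyclohexyl]deca-1,3,5,7,9-pentaene
Conditions: CHI3, CrCl2 (excess), THF–dioxane, 0 °C to rt, dark
Reagents that add atoms: iodoform, IC(I)I
Why: Takai olefination; the geminal dichromium species made from CHI3 and divalent chromium adds to the aldehyde and eliminates to the (E)-iodoalkene, creating the C15=C15' olefin with iodine on C15'.

**Fragment with the ε ring (C18 alkyne)**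

Step 14
Reactants: 15 (3E)-4-[(1R)-2,6,6-trimethylcyclohex-2-en-1-yl]but-3-en-2-one ((R)-α-ionone)
Product: 16 (2E,4E)-3-methyl-5-[(1R)-2,6,6-trimethylcyclohex-2-en-1-yl]penta-2,4-dienenitrile
Conditions: (EtO)2P(O)CH2CN, NaH, THF, 0 °C to rt; 9'E isomer separated
Reagents that add atoms: diethyl cyanomethylphosphonate, CCOP(=O)(OCC)CC#N
Why: Horner–Wadsworth–Emmons olefination of the methyl ketone should favour the 9'E nitrile, and the stabilised anion is too weak a base to remove the γ-hydrogen at C6', so the stereocentre is kept.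

Step 15
Reactants: 16 (2E,4E)-3-methyl-5-[(1R)-2,6,6-trimethylcyclohex-2-en-1-yl]penta-2,4-dienenitrile
Product: 17 (2E,4E)-3-methyl-5-[(1R)-2,6,6-trimethyl-4-oxocyclohex-2-en-1-yl]penta-2,4-dienenitrile
Conditions: t-BuOOH (70% aq.), Rh2(cap)4 (1 mol %, cap = caprolactamate), ClCH2CH2Cl, 40 °C, no added base
Reagents that add atoms: tert-butyl hydroperoxide, CC(C)(C)OO
Why: Allylic C–H oxidation by a tert-butylperoxy radical chain at the ring methylene C3' next to the trisubstituted C4'=C5' olefin should give the enone, as it does for α-ionone itself; the doubly allylic C6'–H is shielded by the gem-dimethyl group and base is left out to avoid epimerising C6'.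

Step 16
Reactants: 17 (2E,4E)-3-methyl-5-[(1R)-2,6,6-trimethyl-4-oxocyclohex-2-en-1-yl]penta-2,4-dienenitrile
Product: 18 (2E,4E)-5-[(1R,4R)-4-hydroxy-2,6,6-trimethylcyclohex-2-en-1-yl]-3-methylpenta-2,4-dienenitrile
Conditions: LiBH(sBu)3, THF, −78 °C; aqueous NH4Cl
Reagents that add atoms: none
Why: 1,2-Reduction by the bulky hydride should occur from the face opposite the axial C1' methyl group (the side chain at C6' sits pseudo-axial to avoid allylic strain with the C5' methyl), which places the new C3' hydroxyl trans to the side chain (3'R).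

Step 17
Reactants: 18 (2E,4E)-5-[(1R,4R)-4-hydroxy-2,6,6-trimethylcyclohex-2-en-1-yl]-3-methylpenta-2,4-dienenitrile
Product: 19 (2E,4E)-5-[(1R,4R)-4-[(tert-butyldimethylsilyl)oxy]-2,6,6-trimethylcyclohex-2-en-1-yl]-3-methylpenta-2,4-dienenitrile
Conditions: TBSCl, imidazole, DMF, rt
Reagents that add atoms: tert-butyldimethylsilyl chloride, CC(C)(C)[Si](C)(C)Cl
Why: Standard silylation of the secondary allylic alcohol, so that no protic group is left for the organoaluminium chemistry of the key step.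

Step 18
Reactants: 19 (2E,4E)-5-[(1R,4R)-4-[(tert-butyldimethylsilyl)oxy]-2,6,6-trimethylcyclohex-2-en-1-yl]-3-methylpenta-2,4-dienenitrile
Product: 20 (2E,4E)-5-[(1R,4R)-4-[(tert-butyldimethylsilyl)oxy]-2,6,6-trimethylcyclohex-2-en-1-yl]-3-methylpenta-2,4-dienal
Conditions: iBu2AlH (1.3 equiv), toluene, −78 °C; Rochelle salt, then wet silica gel
Reagents that add atoms: water, O
Why: DIBAL half-reduction of the nitrile and hydrolytic work-up should give the C15 dienal with the olefin geometry unchanged.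

Step 19
Reactants: 20 (2E,4E)-5-[(1R,4R)-4-[(tert-butyldimethylsilyl)oxy]-2,6,6-trimethylcyclohex-2-en-1-yl]-3-methylpenta-2,4-dienal
Product: 21 tert-butyldimethylsilyl ether of (1R,4R)-3,5,5-trimethyl-4-[(1E,3E,5E)-3-methyl-8-(trimethylsilyl)octa-1,3,5-trien-7-yn-1-yl]cyclohex-2-en-1-ol
Conditions: (EtO)2P(O)CH2C≡CSiMe3, LiN(SiMe3)2, THF, −78 to 0 °C
Reagents that add atoms: diethyl [3-(trimethylsilyl)prop-2-yn-1-yl]phosphonate, CCOP(=O)(OCC)CC#C[Si](C)(C)C
Why: Horner–Wadsworth–Emmons olefination with the lithiated silylpropargyl phosphonate should give the conjugated (E)-enyne, forming the C11'=C12' olefin and bringing in C12'–C14'.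

Step 20
Reactants: 21 tert-butyldimethylsilyl ether of (1R,4R)-3,5,5-trimethyl-4-[(1E,3E,5E)-3-methyl-8-(trimethylsilyl)octa-1,3,5-trien-7-yn-1-yl]cyclohex-2-en-1-ol
Product: 22 tert-butyldimethylsilyl ether of (1R,4R)-3,5,5-trimethyl-4-[(1E,3E,5E)-3-methylocta-1,3,5-trien-7-yn-1-yl]cyclohex-2-en-1-ol
Conditions: K2CO3 (cat.), MeOH–THF, rt
Reagents that add atoms: none
Why: Methoxide-catalysed protodesilylation cleaves only the C(sp)–Si bond and leaves the secondary silyl ether in place, exposing the terminal alkyne C13'≡C14'–H.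

**Union and end game**

Step 21
Reactants: 22 tert-butyldimethylsilyl ether of (1R,4R)-3,5,5-trimethyl-4-[(1E,3E,5E)-3-methylocta-1,3,5-trien-7-yn-1-yl]cyclohex-2-en-1-ol; 14 (1E,3E,5E,7E,9E)-1-iodo-4,8-dimethyl-10-[(1S,2S,4S)-4-[(tert-butyldimethylsilyl)oxy]-2,6,6-trimethyl-1,2-bis[(triethylsilyl)oxy]cyclohexyl]deca-1,3,5,7,9-pentaene
Product: 24 (3S,5S,6S,3'R,6'R)-3,3'-bis-O-(tert-butyldimethylsilyl)-5,6-bis-O-(triethylsilyl)-5,6-dihydro-β,ε-carotene-3,5,6,3'-tetrol, via C19 alkenyldimethylalane 23 (not isolated)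
Conditions: AlMe3 (2.2 equiv), Cp2ZrCl2 (25 mol %), ClCH2CH2Cl, rt; volatiles removed; then 14 (0.9 equiv), Pd2(dba)3 (2.5 mol %), P(2-furyl)3 (10 mol %), ZnCl2 (30 mol %), THF–DMF, rt, dark
Reagents that add atoms: trimethylaluminium, C[Al](C)C
Why: Cp2ZrCl2-activated AlMe3 adds methyl and AlMe2 syn across the terminal alkyne of 22 (methyl to the internal C13', aluminium to the terminal C14') to give the (E)-alkenylalane 23; after removal of excess AlMe3, zerovalent palladium inserts into the C15'–I bond of 14, the alkenyl group is relayed from aluminium through zinc to palladium, and reductive elimination forms the C14'–C15' bond with retention of both olefin geometries. The closest known reaction type is the tandem Zr-catalysed carboalumination/Pd–Zn co-catalysed alkenyl–alkenyl (Negishi) cross-coupling, which is established for this very position (C14–C15) of carotene and retinoid polyenes. No ring is closed and no stereocentre is created; the only stereochemical elements are the C13'=C14' geometry, fixed by the syn addition, and the C15=C15' geometry, carried in from the Takai iodide. The step needs regioselective methyl delivery to the internal alkyne carbon (secured by the terminal, conjugated alkyne), transfer of the alkenyl rather than a methyl group from aluminium (secured by the zinc relay and removal of AlMe3), and the absence of protic or easily ionised groups (secured by silylation of all four oxygens and by running the coupling in THF–DMF, which tempers the Lewis acidity). In one operation it should install the C20' methyl carbon, set the trisubstituted E-olefin and join the C19 and C21 halves into the complete C40 skeleton.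

Step 22
Reactants: 24 (3S,5S,6S,3'R,6'R)-3,3'-bis-O-(tert-butyldimethylsilyl)-5,6-bis-O-(triethylsilyl)-5,6-dihydro-β,ε-carotene-3,5,6,3'-tetrol
Product: 25 (3S,5S,6S,3'R,6'R)-5,6-dihydro-β,ε-carotene-3,5,6,3'-tetrol (target)
Conditions: Bu4NF (6 equiv), THF, rt, dark; crystallisation
Reagents that add atoms: none
Why: Fluoride-driven cleavage of all four Si–O bonds in a non-acidic medium should free the tetrol without ionising the tertiary allylic C6 hydroxyl and without touching any stereocentre or olefin.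

**Compound list**
1 | (4R,6R)-4-hydroxy-2,2,6-trimethylcyclohexan-1-one (actinol) | O=C1C(C)(C)C[C@H](O)C[C@H]1C | starting material
2 | (4R,6R)-4-[(tert-butyldimethylsilyl)oxy]-2,2,6-trimethylcyclohexan-1-one | O=C1C(C)(C)C[C@H](O[Si](C)(C)C(C)(C)C)C[C@H]1C | intermediate
3 | (4R)-4-[(tert-butyldimethylsilyl)oxy]-2,6,6-trimethylcyclohex-1-en-1-yl trifluoromethanesulfonate | FC(F)(F)S(=O)(=O)OC1=C(C)C[C@@H](O[Si](C)(C)C(C)(C)C)CC1(C)C | intermediate
4 | methyl (4R)-4-[(tert-butyldimethylsilyl)oxy]-2,6,6-trimethylcyclohex-1-ene-1-carboxylate | COC(=O)C1=C(C)C[C@@H](O[Si](C)(C)C(C)(C)C)CC1(C)C | intermediate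
5 | [(4R)-4-[(tert-butyldimethylsilyl)oxy]-2,6,6-trimethylcyclohex-1-en-1-yl]methanol | OCC1=C(C)C[C@@H](O[Si](C)(C)C(C)(C)C)CC1(C)C | intermediate
6 | [(1R,4S,6R)-4-[(tert-butyldimethylsilyl)oxy]-2,2,6-trimethyl-7-oxabicyclo[4.1.0]heptan-1-yl]methanol (oxirane trans to silyloxy) | OC[C@]12C(C)(C)C[C@H](O[Si](C)(C)C(C)(C)C)C[C@@]1(C)O2 | intermediate
7 | (1S,2R,5S)-5-[(tert-butyldimethylsilyl)oxy]-2-hydroxy-2-(hydroxymethyl)-1,3,3-trimethylcyclohexyl benzoate | OC[C@]1(O)C(C)(C)C[C@H](O[Si](C)(C)C(C)(C)C)C[C@]1(C)OC(=O)c1ccccc1 | intermediate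
8 | (1S,2S,5S)-5-[(tert-butyldimethylsilyl)oxy]-2-formyl-2-hydroxy-1,3,3-trimethylcyclohexyl benzoate | O=C[C@]1(O)C(C)(C)C[C@H](O[Si](C)(C)C(C)(C)C)C[C@]1(C)OC(=O)c1ccccc1 | intermediate
9 | (1S,2S,5S)-5-[(tert-butyldimethylsilyl)oxy]-2-[(1E,3E)-4-cyano-3-methylbuta-1,3-dien-1-yl]-2-hydroxy-1,3,3-trimethylcyclohexyl benzoate | N#C/C=C(C)/C=C/[C@]1(O)C(C)(C)C[C@H](O[Si](C)(C)C(C)(C)C)C[C@]1(C)OC(=O)c1ccccc1 | intermediate
10 | (2E,4E)-5-[(1S,2S,4S)-4-[(tert-butyldimethylsilyl)oxy]-1,2-dihydroxy-2,6,6-trimethylcyclohexyl]-3-methylpenta-2,4-dienal | O=C/C=C(C)/C=C/[C@]1(O)C(C)(C)C[C@H](O[Si](C)(C)C(C)(C)C)C[C@]1(C)O | intermediate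
11 | (2E,4E,6E,8E)-9-[(1S,2S,4S)-4-[(tert-butyldimethylsilyl)oxy]-1,2-dihydroxy-2,6,6-trimethylcyclohexyl]-3,7-dimethylnona-2,4,6,8-tetraenenitrile | N#C/C=C(C)/C=C/C=C(C)/C=C/[C@]1(O)C(C)(C)C[C@H](O[Si](C)(C)C(C)(C)C)C[C@]1(C)O | intermediate
12 | (2E,4E,6E,8E)-9-[(1S,2S,4S)-4-[(tert-butyldimethylsilyl)oxy]-2,6,6-trimethyl-1,2-bis[(triethylsilyl)oxy]cyclohexyl]-3,7-dimethylnona-2,4,6,8-tetraenenitrile | N#C/C=C(C)/C=C/C=C(C)/C=C/[C@]1(O[Si](CC)(CC)CC)C(C)(C)C[C@H](O[Si](C)(C)C(C)(C)C)C[C@]1(C)O[Si](CC)(CC)CC | intermediate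
13 | (2E,4E,6E,8E)-9-[(1S,2S,4S)-4-[(tert-butyldimethylsilyl)oxy]-2,6,6-trimethyl-1,2-bis[(triethylsilyl)oxy]cyclohexyl]-3,7-dimethylnona-2,4,6,8-tetraenal | O=C/C=C(C)/C=C/C=C(C)/C=C/[C@]1(O[Si](CC)(CC)CC)C(C)(C)C[C@H](O[Si](C)(C)C(C)(C)C)C[C@]1(C)O[Si](CC)(CC)CC | intermediate
14 | (1E,3E,5E,7E,9E)-1-iodo-4,8-dimethyl-10-[(1S,2S,4S)-4-[(tert-butyldimethylsilyl)oxy]-2,6,6-trimethyl-1,2-bis[(triethylsilyl)oxy]cyclohexyl]deca-1,3,5,7,9-pentaene (C21 iodide) | I/C=C/C=C(C)/C=C/C=C(C)/C=C/[C@]1(O[Si](CC)(CC)CC)C(C)(C)C[C@H](O[Si](C)(C)C(C)(C)C)C[C@]1(C)O[Si](CC)(CC)CC | intermediate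
15 | (3E)-4-[(1R)-2,6,6-trimethylcyclohex-2-en-1-yl]but-3-en-2-one ((R)-α-ionone) | CC1=CCCC(C)(C)[C@H]1/C=C/C(C)=O | starting material
16 | (2E,4E)-3-methyl-5-[(1R)-2,6,6-trimethylcyclohex-2-en-1-yl]penta-2,4-dienenitrile | CC1=CCCC(C)(C)[C@H]1/C=C/C(C)=C/C#N | intermediate
17 | (2E,4E)-3-methyl-5-[(1R)-2,6,6-trimethyl-4-oxocyclohex-2-en-1-yl]penta-2,4-dienenitrile | CC1=CC(=O)CC(C)(C)[C@H]1/C=C/C(C)=C/C#N | intermediate
18 | (2E,4E)-5-[(1R,4R)-4-hydroxy-2,6,6-trimethylcyclohex-2-en-1-yl]-3-methylpenta-2,4-dienenitrile | CC1=C[C@H](O)CC(C)(C)[C@H]1/C=C/C(C)=C/C#N | intermediate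
19 | (2E,4E)-5-[(1R,4R)-4-[(tert-butyldimethylsilyl)oxy]-2,6,6-trimethylcyclohex-2-en-1-yl]-3-methylpenta-2,4-dienenitrile | CC1=C[C@H](O[Si](C)(C)C(C)(C)C)CC(C)(C)[C@H]1/C=C/C(C)=C/C#N | intermediate
20 | (2E,4E)-5-[(1R,4R)-4-[(tert-butyldimethylsilyl)oxy]-2,6,6-trimethylcyclohex-2-en-1-yl]-3-methylpenta-2,4-dienal | CC1=C[C@H](O[Si](C)(C)C(C)(C)C)CC(C)(C)[C@H]1/C=C/C(C)=C/C=O | intermediate
21 | tert-butyldimethylsilyl ether of (1R,4R)-3,5,5-trimethyl-4-[(1E,3E,5E)-3-methyl-8-(trimethylsilyl)octa-1,3,5-trien-7-yn-1-yl]cyclohex-2-en-1-ol | CC1=C[C@H](O[Si](C)(C)C(C)(C)C)CC(C)(C)[C@H]1/C=C/C(C)=C/C=C/C#C[Si](C)(C)C | intermediate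
22 | tert-butyldimethylsilyl ether of (1R,4R)-3,5,5-trimethyl-4-[(1E,3E,5E)-3-methylocta-1,3,5-trien-7-yn-1-yl]cyclohex-2-en-1-ol (C18 alkyne) | CC1=C[C@H](O[Si](C)(C)C(C)(C)C)CC(C)(C)[C@H]1/C=C/C(C)=C/C=C/C#C | intermediate
23 | dimethyl[(1E,3E,5E,7E)-2,6-dimethyl-8-[(1R,4R)-4-[(tert-butyldimethylsilyl)oxy]-2,6,6-trimethylcyclohex-2-en-1-yl]octa-1,3,5,7-tetraen-1-yl]alumane (C19 alkenyldimethylalane) | CC1=C[C@H](O[Si](C)(C)C(C)(C)C)CC(C)(C)[C@H]1/C=C/C(C)=C/C=C/C(C)=C/[Al](C)C | intermediate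
24 | (3S,5S,6S,3'R,6'R)-3,3'-bis-O-(tert-butyldimethylsilyl)-5,6-bis-O-(triethylsilyl)-5,6-dihydro-β,ε-carotene-3,5,6,3'-tetrol | CC1=C[C@H](O[Si](C)(C)C(C)(C)C)CC(C)(C)[C@H]1/C=C/C(C)=C/C=C/C(C)=C/C=C/C=C(C)/C=C/C=C(C)/C=C/[C@]1(O[Si](CC)(CC)CC)C(C)(C)C[C@H](O[Si](C)(C)C(C)(C)C)C[C@]1(C)O[Si](CC)(CC)CC | intermediate
25 | (3S,5S,6S,3'R,6'R)-5,6-dihydro-β,ε-carotene-3,5,6,3'-tetrol | CC1=C[C@H](O)CC(C)(C)[C@H]1/C=C/C(C)=C/C=C/C(C)=C/C=C/C=C(C)/C=C/C=C(C)/C=C/[C@]1(O)C(C)(C)C[C@H](O)C[C@]1(C)O | target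

**Step count**
Total: 22 steps. Longest linear sequence: 15 steps (steps 1–13, 21, 22).

**Steps most likely to fail**

Step 21. What may go wrong: methyl rather than alkenyl transfer to palladium, protonolysis of the alkenylalane, or Lewis-acid ionisation of the tertiary allylic C6 silyl ether before the coupling is complete. Fallback (metalation and coupling are separated and the polarity of the union is reversed): setting out from 22 and 13, the alane 23 would be generated as in step 21 but quenched with I2 (THF, −30 °C) to give the C19 (E)-alkenyl iodide F1. Aldehyde 13 would be converted by a Takai–Utimoto boron olefination (Cl2CHBpin, CrCl2, LiI, THF) into the C21 (E)-alkenyl pinacol boronate F2. A Suzuki–Miyaura coupling of F1 with F2 (Pd(PPh3)4, aqueous K3PO4, THF, rt), free of Lewis acids, would come back to the route at 24.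

Step 6. What may go wrong: bimolecular attack on the hindered lower face of C5 is slow, so that ionisation at C5 (elimination to an allylic alcohol, loss of inversion) or isopropoxide transfer from titanium competes. Fallback (intramolecular instead of intermolecular oxygen delivery): setting out from 6, PhNCO/pyridine would give the phenylurethane F3. With BF3·OEt2 (Et2O, −20 °C) the urethane carbonyl oxygen, held on the face opposite the oxirane, should attack C5 through a cis-fused six-membered transition state to give the cyclic N-phenyl iminocarbonate F4. Dilute aqueous acid would hydrolyse this to the cyclic 5,7-carbonate F5, and K2CO3/MeOH would free the triol F6. TEMPO/PhI(OAc)2 would give the dihydroxy aldehyde F7, the phosphonate of step 8 the dihydroxy nitrile F8, and iBu2AlH reduction with hydrolytic work-up would come back to the route at 10.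

Step 16. What may go wrong: hydride delivery to the other face of the enone (poor or reversed facial selectivity), giving the 3',6'-cis alcohol. Fallback (inversion instead of direct control): setting out from 17, the reduction would be run to the cis alcohol F9 as the accepted main product. A Mitsunobu reaction (PhCO2H, PPh3, diisopropyl azodicarboxylate, THF) would invert C3' to the trans benzoate F10, and methanolysis (K2CO3, MeOH) would come back to the route at 18.

**Further compounds**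
F1 | step 21 | tert-butyldimethylsilyl ether of (1R,4R)-4-[(1E,3E,5E,7E)-8-iodo-3,7-dimethylocta-1,3,5,7-tetraen-1-yl]-3,5,5-trimethylcyclohex-2-en-1-ol (C19 alkenyl iodide) | CC1=C[C@H](O[Si](C)(C)C(C)(C)C)CC(C)(C)[C@H]1/C=C/C(C)=C/C=C/C(C)=C/I
F2 | step 21 | pinacol (1E,3E,5E,7E,9E)-4,8-dimethyl-10-[(1S,2S,4S)-4-[(tert-butyldimethylsilyl)oxy]-2,6,6-trimethyl-1,2-bis[(triethylsilyl)oxy]cyclohexyl]deca-1,3,5,7,9-pentaen-1-ylboronate (C21 alkenyl boronate) | CC1(C)OB(OC1(C)C)/C=C/C=C(C)/C=C/C=C(C)/C=C/[C@]1(O[Si](CC)(CC)CC)C(C)(C)C[C@H](O[Si](C)(C)C(C)(C)C)C[C@]1(C)O[Si](CC)(CC)CC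
F3 | step 6 | N-phenylcarbamate (phenylurethane) of epoxy alcohol 6 | O=C(Nc1ccccc1)OC[C@]12C(C)(C)C[C@H](O[Si](C)(C)C(C)(C)C)C[C@@]1(C)O2
F4 | step 6 | cyclic N-phenyl iminocarbonate bridging O5 and O7 (cis-fused 1,3-dioxane, free C6 hydroxyl trans to O5) | c1ccccc1N=C1OC[C@]2(O)C(C)(C)C[C@H](O[Si](C)(C)C(C)(C)C)C[C@]2(C)O1
F5 | step 6 | cyclic 5,7-carbonate (cis-fused 1,3-dioxan-2-one, free C6 hydroxyl) | O=C1OC[C@]2(O)C(C)(C)C[C@H](O[Si](C)(C)C(C)(C)C)C[C@]2(C)O1
F6 | step 6 | (1R,2S,4S)-4-[(tert-butyldimethylsilyl)oxy]-1-(hydroxymethyl)-2,6,6-trimethylcyclohexane-1,2-diol | OC[C@]1(O)C(C)(C)C[C@H](O[Si](C)(C)C(C)(C)C)C[C@]1(C)O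
F7 | step 6 | (1S,2S,4S)-4-[(tert-butyldimethylsilyl)oxy]-1,2-dihydroxy-2,6,6-trimethylcyclohexane-1-carbaldehyde | O=C[C@]1(O)C(C)(C)C[C@H](O[Si](C)(C)C(C)(C)C)C[C@]1(C)O
F8 | step 6 | (2E,4E)-5-[(1S,2S,4S)-4-[(tert-butyldimethylsilyl)oxy]-1,2-dihydroxy-2,6,6-trimethylcyclohexyl]-3-methylpenta-2,4-dienenitrile | N#C/C=C(C)/C=C/[C@]1(O)C(C)(C)C[C@H](O[Si](C)(C)C(C)(C)C)C[C@]1(C)O
F9 | step 16 | (2E,4E)-5-[(1R,4S)-4-hydroxy-2,6,6-trimethylcyclohex-2-en-1-yl]-3-methylpenta-2,4-dienenitrile (cis alcohol) | CC1=C[C@@H](O)CC(C)(C)[C@H]1/C=C/C(C)=C/C#N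
F10 | step 16 | (1R,4R)-4-[(1E,3E)-4-cyano-3-methylbuta-1,3-dien-1-yl]-3,5,5-trimethylcyclohex-2-en-1-yl benzoate (trans benzoate) | CC1=C[C@H](OC(=O)c2ccccc2)CC(C)(C)[C@H]1/C=C/C(C)=C/C#N
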